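The numbers of this flask are made up; the result is computed.

How much target stands in each flask at the end, and which flask leads?

common to all: starting material 0.20 M; reagent 5.00 equiv; precatalyst 0.05 mol%; time 80 s
- winter: temperature 25 °C
- dawn: temperature 55 °C
- summer: temperature 85 °C

    starting material + reagent ⇌ target (K1 = 9.01 M⁻¹, k1 = 0.0813 M⁻¹ s⁻¹, Ea1 = 40.0 kJ mol⁻¹, ΔH1 = −53.0 kJ mol⁻¹)
    starting material + reagent ⇌ isomer of the product (K2 = 224 M⁻¹, k2 = 0.00421 M⁻¹ s⁻¹, Ea2 = 70.0 kJ mol⁻¹, ΔH2 = −38.0 kJ mol⁻¹)
    target + catalyst ⇌ isomer of the product + catalyst, rate k3*[catalyst]*[target] forward; the back reaction follows from the equilibrium constant (k3 = 363 M⁻¹ s⁻¹, Ea3 = 42.0 kJ mol⁻¹)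
    precatalyst → catalyst (k4 = 0.362 s⁻¹, Ea4 = 67.0 kJ mol⁻¹)
    (constants at 25 °C)

- the list of constants is for 25 °C, to be carried to other temperatures by the activation energies and enthalpies

1. which flask leads in amount of target, in percent of the starting material charged ("all alike" within 1.5 percentage points) (winter / dawn / summer / all alike)
2. how much target is there at the end, in percent of the starting material charged: winter
3. how much target is there at the end, in percent of the starting material charged: dawn
4. how much target is there at the end, in percent of the starting material charged: summer

I ask what end state the catalyst is heading for, then how fast winter approaches it.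

1. End state. The catalysed exchange has the constant K, equal to the isomer constant over the target constant: 24.9 in winter and 68.5 in summer. Let F be one over one plus K, the target's equilibrium share of target and isomer of the product. This floor is 3.87% in winter and 1.44% in summer. I ignore leftover starting material here.

2. Clock. The catalyst charge is 0.100 mM. Forward and back exchange together give the winter rate constant d = 0.0378 s⁻¹. The drain half-life D, 18.4 s, is the time in which target's excess over its floor halves. The catalyst's waking half-life, 1.91 s, is shorter than D, so I take the catalyst as present from the start. Winter's 80 s holds 4.36 spans of D.

3. Lower bound. The share of starting material entering through target is 0.951. If that share were target at time zero, winter would end at 8.32%.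

4. Upper bound. Target is really fed over time. With reagent at its lowest, 0.800 M, the feed constant is 0.0650 s⁻¹. Two consecutive first-order steps then give 13.3%. This top is soft, since I ignore the return of target to starting material.

5. Hot flasks. In summer the drain half-life is near 1.07 s, far shorter than 80 s, so I place summer near its floor and dawn between 1.44% and 3.87%. Winter's lower bound exceeds that dawn ceiling, so I pick winter: kinetic control there, thermodynamic control in the hot flasks.

The forecast says winter, with 13.5% (11% to 16%), 2.25% (2% to 2.6%) and 1.35% (1.2% to 1.5%). Its ground: “winter is still under kinetic control and keeps the most target”. Its winter value stands just above my top, and its summer value below my floor.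

The simulation gives winter as the leader, with 12.8% in winter, 2.22% in dawn and 1.34% in summer. The winter value stands above my lower bound and below my top.

In winter at 80.0 s, the exchange alone relaxes with half-life 18.4 s, shorter than the reaction time, and target is made at 0.189 of the rate at which it is used up, each step taken net. Even so, 4.36 spans of D leave winter at 12.8%, against 3.85% after 800 s.

Winter read at 20 s holds 1.09 spans of D, and the fed reckoning gives 46.9% target. That flask shows 46.4%.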